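Atom numbers are those of the ent-kaurane skeleton (C1–C20; O1, O6, O19 and O20 are the oxygens on those carbons). Compound numbers are those of the list after the steps.

## Analysis of the target

The target 31 is a 6,7-seco-ent-kauranoid of the spirolactone type. It has a cyclohexane ring A (C1–C5, C10), a δ-lactone (C10, C20, O20, C7, C8, C9) spiro-fused to ring A at C10, and a bicyclo[3.2.1]octane (rings C and D) fused to the lactone at C8–C9 that carries the 15-oxo-16-methylene unit. There are seven stereocentres, C1, C4, C5 and C10 on ring A and C8, C9 and C13 in the bicycle; C4, C8 and C10 are quaternary. On ring A, O1, C19, C6 and C20 lie on one face and C18, H5 and C9 on the other. Across the spiro centre, C11 lies on the side of C1 and H9 on the side of C5; C15 and H9 are cis on the lactone, and C13 is fixed by the bridge once C8 is set. The sensitive groups are the exo-methylene enone (a Michael acceptor), the non-enolisable β-keto lactone at C8 (retro-Claisen cleavage with nucleophilic base) and two acetates beside a free primary alcohol (acyl migration), so the late steps must be neither basic nor nucleophilic. The difficulty lies in the contiguous C4–C5–C10 array with two quaternary carbons, in telling four oxygenated carbons on ring A apart, and in setting C9 next to a spiro carbon that is flanked by substituents on both C1 and C5. The strategy rests on one feature: O1 and C19 sit on the para-related C1 and C4 on the same face, which is what reduction of a C19(=O)–O1 lactone bridge across ring A gives. With C6 and C20 cis on that face as well, ring A maps onto the bridged cycloadduct of pyrone 2 and the (E)-enal 13.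

## Retrosynthetic reasoning

31 ⇐ 30 ⇐ 28. The last operations are removal of the O6 silyl group and introduction of C17. The enone is the most fragile element, so C16=C17 is made after every reduction. In 28, C16 is the only enolisable carbon, so a Mannich methylenation cannot go elsewhere, and the alkene cannot move into the ring because C13 is a bridgehead.

28 ⇐ 27 ⇐ 26. C12 bears no oxygen in 31, but a C12 carbonyl is what makes C13 a nucleophile. It is accepted as a temporary control element and removed through dithiolane 27. The forward step has to tell the C12 carbonyl from the C15 carbonyl, which the quaternary C8 next to C15 should allow.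

26 ⇐ 24 (through 25). The C13–C16 bond is cut. It is cut there and not at C8–C15 or C15–C16 because C16 is α to the C15 ketone and can carry a leaving group, while C13 is the carbon of a regiodefined enol ether that the preceding cycloaddition delivers. A polar 5-exo-tet closure has none of the 5-exo versus 6-endo ambiguity of a radical addition to an unpolarised C12=C13 bond. The forward step must release the enolate without letting it equilibrate; the bridge then dictates C13.

24 ⇐ 22 + 23. The C8–C14 and C9–C11 bonds are cut as a [4+2] cycloaddition. This gives ring C, the quaternary C8 and the C8/C9 pair in one step, and the cis relation of C15 and H9 comes automatically from addition to the endocyclic alkene. The forward step has to select the face of C8=C9 that is syn to C1.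

22 ⇐ 20 (through 21) ⇐ 19 ⇐ 18. The C8=C9 bond (Knoevenagel condensation) and the O20–C7 ester bond are cut. The lactone is thereby assembled from the two groups on C10, the C9 aldehyde and O20, and the reagent brings C7, C8, C15, C16 and the leaving group in one piece. It makes C8=C9 doubly activated. Before that, C9 and then O20 are unmasked, in this order so that the free O20 hydroxyl never meets acid or base next to the O1 acetate.

18 ⇐ 17 ⇐ 16 ⇐ 15 ⇐ 14. The two acetates come from a 1,19-diol, and the diol from hydride opening of the lactone bridge, which shows that O1 and C19 can be carried as one functional group. The C9 aldehyde has to be masked for this (16), and C2=C3 is saturated first (15) so that the bicycle can no longer fragment by decarboxylative cycloreversion.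

14 ⇐ 2 + 13. The C1–C10 and C4–C5 bonds are cut. This is the central disconnection: two flat, achiral pieces give all four stereocentres and both quaternary carbons of ring A. The four oxygenated carbons also arrive already differentiated (C9 aldehyde, C19/O1 lactone, two different ethers). The forward reaction has to overcome the low reactivity of a trisubstituted enal towards a weak diene, keep the bridge, and control regiochemistry, endo orientation and absolute sense.

13 ⇐ 12 ⇐ 11 ⇐ 6 + 7 + 8 (through 9 and 10). The C5=C10 bond is cut as a Horner–Wadsworth–Emmons olefination. The oxa-Michael/olefination sequence places the O20 protecting group from 7 and the O6 protecting group from 6 on different oxygens from the start. The olefination must put the ester trans to C6, so that C20 and C6 are cis. Aldehyde 6 comes from the symmetric diol 3 through 4 and ozonide 5.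

2 ⇐ 1. The C18 methyl group is introduced by cross-coupling at the C–Br bond of 1.

## Alternatives that were turned down

Alternative 1: The exocyclic bonds C5–C6 and C10–C20 would be made together by an intramolecular [2+2] photocycloaddition, the C5=C10 bond of a ring A enone adding a vinylsilane tethered through O19, to give the cyclobutane A1. In its favour, enone–alkene photocycloaddition with a short tether is a dependable reaction class, on that point more certain than the pyrone cycloaddition chosen here. The tether from the axial C19 oxygen delivers both new carbons to the C19 face and creates the quaternary C10 under neutral conditions. Against it, A1 contains a C6–C20 bond that the target does not have. It would have to be cleaved regioselectively, and C20 would then need an oxygen on a neopentyl carbon with no handle. The step sets two stereocentres only, needs an enantiopure C4 quaternary centre beforehand and a stereoselective reduction at C1 afterwards, and leaves rings C and D and the lactone to be built from a three-carbon chain. The chosen strategy sets C1, C4, C5 and C10 at once with every oxygenated carbon at a usable oxidation level, at the price of a less certain key step.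

Alternative 2: The C13–C16 bond would be formed by attack of a C12 silyl enol ether on the terminal alkyne of a C8 propargyl group activated by a cationic gold complex such as Ph3PAuNTf2, giving A2 with the exo-methylene group in place. In its favour, this 5-exo-dig carbocyclisation is well established for bicyclo[3.2.1]octanes and delivers C16=C17 directly. On that point it is stronger than the ring D closure used here, which needs a separate methylenation. Against it, A2 has oxygen at C12 and none at C15, so a deoxygenation and an allylic oxidation plus an alcohol oxidation follow, and its silyl and PMB groups must be exchanged for the acetates. A propargyl group on C8 also leaves the C8=C9 alkene singly activated for ring C formation. Above all the step is silent on ring A, where four of the seven stereocentres and two quaternary carbons lie. The route chosen here uses the same polarity (a C12 enol ether making C13 nucleophilic) but with C15 already a ketone, and spends its key step on ring A.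

Alternative 3: The C5–C10 bond would be formed by a semipinacol ring expansion. A Lewis acid opens a C10–C20 epoxide at its tertiary carbon, and C5 of a cyclopentanol migrates from C1 to C10, giving the ring A ketone A3. In its favour, the 1,2-shift is stereospecific, so C10 would be set with certainty from the epoxide configuration, and the C1 carbonyl and the free O20 hydroxyl appear in the same step. On precedent and on control of C10 alone it is stronger than the cycloaddition. Against it, only one stereocentre is made in the key step. The cyclopentane precursor must already contain C4 and C5 in enantiopure form and a stereodefined epoxy alcohol, and C5 has to migrate in preference to C2. The C1 ketone must then be reduced selectively and three different protecting groups exchanged. The chosen strategy is shorter to ring A and needs no earlier stereocentre, and it offers the C9 aldehyde as the handle for the lactone.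

Key step: step 7

## Route

Remark: the sense of induction of the cinchona primary amine in step 7 cannot be predicted with confidence; the route is written for the quinine-derived amine, and the quinidine-derived pseudoenantiomer takes its place if a pilot run shows the opposite sense.

Step 1
Reactants: 1 3-bromo-2H-pyran-2-one
Product: 2 3-methyl-2H-pyran-2-one
Conditions: MeZnCl, Pd(PPh3)4 (5 mol %), THF, 0 → 23 °C
Reagents that add atoms: methylzinc chloride, C[Zn]Cl
Why: Negishi cross-coupling; the C–Br bond is vinylic and α to the carbonyl group, so it adds readily to zerovalent palladium, and the organozinc reagent does not open the lactone.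

Step 2
Reactants: 3 (Z)-but-2-ene-1,4-diol
Product: 4 (Z)-1,4-bis(tert-butyldiphenylsilyloxy)but-2-ene
Conditions: tBuPh2SiCl (2.2 equiv), imidazole, DMF, 23 °C
Reagents that add atoms: tert-butyl(chloro)diphenylsilane, CC(C)(C)[Si](Cl)(c1ccccc1)c1ccccc1
Why: Standard silylation of both primary alcohols; the symmetric alkene gives two molecules of the aldehyde in the next step.

Step 3
Reactants: 4 (Z)-1,4-bis(tert-butyldiphenylsilyloxy)but-2-ene
Product: 6 2-(tert-butyldiphenylsilyloxy)acetaldehyde, via secondary ozonide 5 (not isolated)
Conditions: O3, CH2Cl2, −78 °C; then PPh3, −78 → 23 °C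
Reagents that add atoms: ozone, [O-][O+]=O
Why: Ozonolysis with reductive work-up cleaves the alkene into two molecules of the silyloxy aldehyde, which is used promptly.

Step 4
Reactants: 7 4-methoxybenzyl alcohol; 8 ethyl 2-(diethoxyphosphoryl)prop-2-enoate; 6 2-(tert-butyldiphenylsilyloxy)acetaldehyde
Product: 11 ethyl (E)-4-(tert-butyldiphenylsilyloxy)-2-[(4-methoxybenzyloxy)methyl]but-2-enoate, via sodium 4-methoxybenzyl oxide 9 (not isolated), via phosphonate carbanion 10 (not isolated)
Conditions: NaH, THF, 0 °C; 8, −78 → 0 °C; then 6, −78 → 23 °C
Reagents that add atoms: none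
Why: Oxa-Michael addition of the alkoxide to the vinylphosphonate gives the stabilised carbanion directly, and its Horner–Wadsworth–Emmons reaction with 6 forms C5=C10. α-Branched phosphonoacetates give mainly the isomer with the ester trans to the aldehyde-derived substituent, which places the C20 and C6 CH2O groups cis; any minor isomer is removed by chromatography.

Step 5
Reactants: 11 ethyl (E)-4-(tert-butyldiphenylsilyloxy)-2-[(4-methoxybenzyloxy)methyl]but-2-enoate
Product: 12 (Z)-4-(tert-butyldiphenylsilyloxy)-2-[(4-methoxybenzyloxy)methyl]but-2-en-1-ol
Conditions: iBu2AlH (2.2 equiv), CH2Cl2, −78 °C; aq. potassium sodium tartrate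
Reagents that add atoms: none
Why: 1,2-Reduction of the enoate to the allylic alcohol; the ethers and the alkene geometry are not affected (the descriptor changes only because of the priority rules).

Step 6
Reactants: 12 (Z)-4-(tert-butyldiphenylsilyloxy)-2-[(4-methoxybenzyloxy)methyl]but-2-en-1-ol
Product: 13 (E)-4-(tert-butyldiphenylsilyloxy)-2-[(4-methoxybenzyloxy)methyl]but-2-enal
Conditions: MnO2, CH2Cl2, 23 °C
Reagents that add atoms: none
Why: Chemoselective oxidation of the allylic alcohol under neutral conditions; the formyl group stays trans to C6, which is also the thermodynamically preferred geometry of a 2-substituted enal.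

Step 7
Reactants: 2 3-methyl-2H-pyran-2-one; 13 (E)-4-(tert-butyldiphenylsilyloxy)-2-[(4-methoxybenzyloxy)methyl]but-2-enal
Product: 14 bridged ring A cycloadduct (2-oxabicyclo[2.2.2]oct-7-en-3-one with C9 formyl and C20 CH2OPMB on C10 and C6 CH2OSitBuPh2 on C5)
Conditions: 9-amino-9-deoxy-epi-quinine (20 mol %), CF3CO2H (40 mol %), 2 (3 equiv), CH2Cl2, 12 kbar, 23 °C
Reagents that add atoms: none
Why: Proposed new method: condensation of the primary amine salt with 13 gives an iminium ion whose β-carbon C5 is attacked by the methyl-bearing terminus of 2 (the future C4, the α-carbon of the dienyl ester and its most nucleophilic end), and the C1–C10 bond closes in the same asynchronous suprafacial [4+2] event before hydrolysis releases 14 and the amine; the closest known reaction types are the high-pressure Diels–Alder reaction of 2-pyrones with acrylic dienophiles with retention of the bridge and primary-amine iminium catalysis of cycloadditions of α-branched enals. Ring A is closed by intermolecular [4+2] cycloaddition, both sigma bonds (C1–C10 and C4–C5) forming on one face of each partner to give the 2-oxabicyclo[2.2.2]octene. C1 and C4 are bridgeheads, so their relative configuration is fixed by the lactone bridge, and the cis relation of C6 and C20 on C5 and C10 is carried over from the E geometry of 13. Placing C6 and C20 on the face of the bridge requires the iminium group to lie endo, under C2=C3, which is favoured by secondary overlap and because the two CH2OR groups then face the hydrogen-free O–C(=O) bridge. The absolute configuration comes from the catalyst, whose protonated quinuclidine and counter-anion block one face of the iminium ion. The regiochemistry needed (C10 to the unsubstituted terminus) avoids vicinal quaternary centres and lets the positive charge that develops in the pyrone sit next to the ring oxygen. A pressure of 12 kbar at ambient temperature uses the negative activation volume of the cycloaddition and keeps 14 from extruding CO2.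

Step 8
Reactants: 14 bridged ring A cycloadduct
Product: 15 saturated bridged lactone aldehyde (2-oxabicyclo[2.2.2]octan-3-one)
Conditions: KO2CN=NCO2K, AcOH, MeOH/CH2Cl2, 0 → 23 °C
Reagents that add atoms: none
Why: Diimide reduction; the strained cis-disubstituted C2=C3 bond of the bicyclooctene is an excellent acceptor, while the aldehyde, the PMB ether and the lactone are inert. Saturation also removes the retro-[4+2] pathway for loss of CO2.

Step 9
Reactants: 15 saturated bridged lactone aldehyde
Product: 16 C9 1,3-dioxolane of 15
Conditions: Me3SiOCH2CH2OSiMe3, TMSOTf (5 mol %), CH2Cl2, −78 → −20 °C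
Reagents that add atoms: 1,2-bis(trimethylsilyloxy)ethane, C[Si](C)(C)OCCO[Si](C)(C)C
Why: Silyl-transfer acetalisation under aprotic, low-temperature conditions, driven by formation of the disiloxane; it works on hindered neopentyl carbonyl groups and spares the PMB ether, the silyl ether and the lactone.

Step 10
Reactants: 16 C9 1,3-dioxolane of 15
Product: 17 ring A 1,19-diol (C9 dioxolane, O20 PMB, O6 SitBuPh2)
Conditions: LiAlH4, THF, 0 °C; aq. NaOH work-up
Reagents that add atoms: none
Why: Hydride reduction of the strained bridging lactone cleaves the C19–O1 acyl bond; C19 becomes CH2OH and O1 a secondary alcohol, both on the face where the bridge stood, and no stereocentre is touched.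

Step 11
Reactants: 17 ring A 1,19-diol
Product: 18 ring A 1,19-diacetate
Conditions: Ac2O, pyridine, DMAP (10 mol %), CH2Cl2, 23 °C
Reagents that add atoms: acetic anhydride, CC(=O)OC(C)=O
Why: DMAP-catalysed acetylation of the primary and the equatorial secondary alcohol installs both acetates of the target in one operation.

Step 12
Reactants: 18 ring A 1,19-diacetate
Product: 19 C9 aldehyde diacetate (O20 PMB)
Conditions: TsOH·H2O (20 mol %), acetone/H2O (10:1), 45 °C
Reagents that add atoms: water, O
Why: Acid-catalysed acetal hydrolysis; the acetates, the PMB ether and the tert-butyldiphenylsilyl ether tolerate this mild aqueous acid, and the aldehyde has no α-hydrogen.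

Step 13
Reactants: 19 C9 aldehyde diacetate
Product: 20 C20 hydroxy C9 aldehyde diacetate
Conditions: DDQ, CH2Cl2/pH 7 buffer (18:1), 0 → 23 °C
Reagents that add atoms: none
Why: Oxidative cleavage of the PMB ether under neutral conditions frees O20 without acid or base, so the neighbouring O1 acetate has no occasion to migrate. The β-hydroxy aldehyde cannot dehydrate because C10 is quaternary, and it is used at once.

Step 14
Reactants: 20 C20 hydroxy C9 aldehyde diacetate
Product: 22 spiro α-(chloroacetyl)-α,β-unsaturated δ-lactone, via chloroacetoacetate ester 21 (not isolated)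
Conditions: 6-(chloromethyl)-2,2-dimethyl-4H-1,3-dioxin-4-one, PhMe, 110 °C; then piperidine/AcOH (20 mol %), 4 Å MS, 23 °C
Reagents that add atoms: 6-(chloromethyl)-2,2-dimethyl-4H-1,3-dioxin-4-one, CC1(C)OC(CCl)=CC(=O)O1
Why: Thermolysis of the dioxinone releases (chloroacetyl)ketene, which acylates O20 under neutral conditions. The intramolecular Knoevenagel condensation of the β-keto ester with the C9 aldehyde then forms C8=C9 and closes the six-membered lactone, helped by the quaternary C10.

Step 15
Reactants: 22 spiro α-(chloroacetyl)-α,β-unsaturated δ-lactone; 23 2-(trimethylsilyloxy)buta-1,3-diene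
Product: 24 ring C cycloadduct with C12 trimethylsilyl enol ether
Conditions: 23 (3 equiv), PhMe, 2,6-di-tert-butyl-4-methylphenol (trace), 23 → 60 °C
Reagents that add atoms: none
Why: Diels–Alder reaction of a 2-acyl-2-enoate, activated by both carbonyl groups on C8, with a 2-silyloxydiene: the CH2 terminus next to the silyloxy carbon bonds to the β-carbon C9 and the other terminus to C8, which closes ring C and leaves the enol ether as C12(OSi)=C13. Suprafacial addition to the endocyclic alkene makes C15 and H9 cis, and the diene should approach the face of C8=C9 syn to C1, because C5 with its CH2OSitBuPh2 group prefers the pseudoaxial position on the lactone half-chair (no allylic strain with H9) and covers the other face. The thermal reaction without Lewis acid keeps the silyl enol ether for the next step.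

Step 16
Reactants: 24 ring C cycloadduct with C12 trimethylsilyl enol ether
Product: 26 tetracyclic 12,15-dione, via tetrabutylammonium enolate 25 (not isolated)
Conditions: Bu4N[Ph3SiF2] (1.1 equiv), Bu4NI (20 mol %), THF, −78 → 0 °C
Reagents that add atoms: none
Why: Fluoride cleaves the trimethylsilyl enol ether to the regiodefined C12 enolate, whose carbon C13 displaces chloride at C16 in a 5-exo-tet SN2 reaction on the α-halo ketone and closes ring D as the bicyclo[3.2.1]octane. C13 can only bond on the face that carries C15, so its configuration follows from C8. One equivalent of fluoride at low temperature should leave the primary tert-butyldiphenylsilyl ether intact.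

Step 17
Reactants: 26 tetracyclic 12,15-dione
Product: 27 C12 1,3-dithiolane
Conditions: HSCH2CH2SH, BF3·OEt2, CH2Cl2, −20 → 0 °C
Reagents that add atoms: ethane-1,2-dithiol, SCCS
Why: Chemoselective dithioketalisation; the C12 carbonyl is flanked by CH2 and CH, whereas the C15 carbonyl is flanked by the quaternary C8, so only C12 should react under mild Lewis acid conditions.

Step 18
Reactants: 27 C12 1,3-dithiolane
Product: 28 tetracyclic 15-ketone (C12 and C16 as CH2)
Conditions: Raney Ni (W-2), EtOH/THF, 23 °C
Reagents that add atoms: none
Why: Reductive desulfurisation turns C12 into CH2; the neutral conditions spare the esters, the lactone and the hindered C15 ketone.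

Step 19
Reactants: 28 tetracyclic 15-ketone
Product: 30 O6 tert-butyldiphenylsilyl ether of the target, via Mannich base 29 (not isolated)
Conditions: (CH2O)n, PhNHMe·CF3CO2H, THF, 65 °C
Reagents that add atoms: formaldehyde (as paraformaldehyde), C=O
Why: Mannich reaction at C16 followed by β-elimination of N-methylaniline under mildly acidic conditions; C16 is the only enolisable carbon, and the new double bond can only be exocyclic because C13 is a bridgehead.

Step 20
Reactants: 30 O6 tert-butyldiphenylsilyl ether of the target
Product: 31 CNP0105570.2
Conditions: HF·pyridine, THF/pyridine, 0 → 23 °C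
Reagents that add atoms: none
Why: Acidic fluoride cleaves the silyl ether without base, so neither acetate should migrate to O6, and the enone and the β-keto lactone are not attacked.

## Compound list

1 | 3-bromo-2H-pyran-2-one | O=C1OC=CC=C1Br | starting material
2 | 3-methyl-2H-pyran-2-one | CC1=CC=COC1=O | intermediate
3 | (Z)-but-2-ene-1,4-diol | OC/C=C\CO | starting material
4 | (Z)-1,4-bis(tert-butyldiphenylsilyloxy)but-2-ene | CC(C)(C)[Si](c1ccccc1)(c1ccccc1)OC/C=C\CO[Si](c1ccccc1)(c1ccccc1)C(C)(C)C | intermediate
5 | 3,5-bis[(tert-butyldiphenylsilyloxy)methyl]-1,2,4-trioxolane (secondary ozonide, configuration immaterial) | CC(C)(C)[Si](c1ccccc1)(c1ccccc1)OCC1OOC(CO[Si](c2ccccc2)(c2ccccc2)C(C)(C)C)O1 | intermediate (not isolated)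
6 | 2-(tert-butyldiphenylsilyloxy)acetaldehyde | O=CCO[Si](c1ccccc1)(c1ccccc1)C(C)(C)C | intermediate
7 | 4-methoxybenzyl alcohol | COc1ccc(CO)cc1 | starting material
8 | ethyl 2-(diethoxyphosphoryl)prop-2-enoate | C=C(C(=O)OCC)P(=O)(OCC)OCC | starting material
9 | sodium 4-methoxybenzyl oxide | COc1ccc(C[O-])cc1.[Na+] | intermediate (not isolated)
10 | sodium salt of ethyl 2-(diethoxyphosphoryl)-3-(4-methoxybenzyloxy)propanoate (phosphonate carbanion) | CCOC(=O)[C-](COCc1ccc(OC)cc1)P(=O)(OCC)OCC.[Na+] | intermediate (not isolated)
11 | ethyl (E)-4-(tert-butyldiphenylsilyloxy)-2-[(4-methoxybenzyloxy)methyl]but-2-enoate (ester trans to the silyloxymethyl group) | CCOC(=O)/C(COCc1ccc(OC)cc1)=C/CO[Si](c1ccccc1)(c1ccccc1)C(C)(C)C | intermediate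
12 | (Z)-4-(tert-butyldiphenylsilyloxy)-2-[(4-methoxybenzyloxy)methyl]but-2-en-1-ol (hydroxymethyl trans to the silyloxymethyl group) | OC/C(COCc1ccc(OC)cc1)=C/CO[Si](c1ccccc1)(c1ccccc1)C(C)(C)C | intermediate
13 | (E)-4-(tert-butyldiphenylsilyloxy)-2-[(4-methoxybenzyloxy)methyl]but-2-enal (C9 formyl trans to C6; C20 and C6 cis) | O=C/C(COCc1ccc(OC)cc1)=C/CO[Si](c1ccccc1)(c1ccccc1)C(C)(C)C | intermediate
14 | bridged cycloadduct, 2-oxabicyclo[2.2.2]oct-7-en-3-one: C4 methyl bridgehead, C5 CH2OSitBuPh2, C10 with formyl (C9) on the face of the C2=C3 bridge and CH2OPMB (C20) on the face of the lactone bridge | O=C[C@]1(COCc3ccc(OC)cc3)[C@@H]2C=C[C@@](C)(C(=O)O2)[C@H]1CO[Si](c4ccccc4)(c5ccccc5)C(C)(C)C | intermediate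
15 | 2,3-dihydro derivative of 14 (2-oxabicyclo[2.2.2]octan-3-one) | O=C[C@]1(COCc3ccc(OC)cc3)[C@@H]2CC[C@@](C)(C(=O)O2)[C@H]1CO[Si](c4ccccc4)(c5ccccc5)C(C)(C)C | intermediate
16 | C9 1,3-dioxolane of 15 | C6(OCCO6)[C@]1(COCc3ccc(OC)cc3)[C@@H]2CC[C@@](C)(C(=O)O2)[C@H]1CO[Si](c4ccccc4)(c5ccccc5)C(C)(C)C | intermediate
17 | ring A diol: C1 OH, C4 CH3 and CH2OH, C5 CH2OSitBuPh2, C10 1,3-dioxolan-2-yl (C9) and CH2OPMB (C20); O1, C19, C6 and C20 on one face | C6(OCCO6)[C@]1(COCc3ccc(OC)cc3)[C@@H](O)CC[C@@](C)(CO)[C@H]1CO[Si](c4ccccc4)(c5ccccc5)C(C)(C)C | intermediate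
18 | 1,19-di-O-acetate of 17 | C6(OCCO6)[C@]1(COCc3ccc(OC)cc3)[C@@H](OC(C)=O)CC[C@@](C)(COC(C)=O)[C@H]1CO[Si](c4ccccc4)(c5ccccc5)C(C)(C)C | intermediate
19 | C9 aldehyde from 18 (O20 PMB, O1 and O19 acetates, O6 SitBuPh2) | O=C[C@]1(COCc3ccc(OC)cc3)[C@@H](OC(C)=O)CC[C@@](C)(COC(C)=O)[C@H]1CO[Si](c4ccccc4)(c5ccccc5)C(C)(C)C | intermediate
20 | C20 alcohol of 19 (β-hydroxy aldehyde) | O=C[C@]1(CO)[C@@H](OC(C)=O)CC[C@@](C)(COC(C)=O)[C@H]1CO[Si](c4ccccc4)(c5ccccc5)C(C)(C)C | intermediate
21 | O20 4-chloro-3-oxobutanoate of 20 | O=C[C@]1(COC(=O)CC(=O)CCl)[C@@H](OC(C)=O)CC[C@@](C)(COC(C)=O)[C@H]1CO[Si](c4ccccc4)(c5ccccc5)C(C)(C)C | intermediate (not isolated)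
22 | spiro unsaturated δ-lactone: C10–C20–O–C7(=O)–C8=C9, C8 bearing the chloroacetyl group (C15, C16) | ClCC(=O)C2=C[C@]1(COC2=O)[C@@H](OC(C)=O)CC[C@@](C)(COC(C)=O)[C@H]1CO[Si](c4ccccc4)(c5ccccc5)C(C)(C)C | intermediate
23 | 2-(trimethylsilyloxy)buta-1,3-diene | C=CC(=C)O[Si](C)(C)C | starting material
24 | ring C cycloadduct: cis-fused lactone/cyclohexene, C8 quaternary with chloroacetyl, C12(OSiMe3)=C13, C11 syn to C1 | ClCC(=O)[C@]23CC=C(O[Si](C)(C)C)C[C@H]2[C@]1(COC3=O)[C@@H](OC(C)=O)CC[C@@](C)(COC(C)=O)[C@H]1CO[Si](c4ccccc4)(c5ccccc5)C(C)(C)C | intermediate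
25 | tetrabutylammonium C12 enolate of the ring C ketone | ClCC(=O)[C@]23CC=C([O-])C[C@H]2[C@]1(COC3=O)[C@@H](OC(C)=O)CC[C@@](C)(COC(C)=O)[C@H]1CO[Si](c4ccccc4)(c5ccccc5)C(C)(C)C.CCCC[N+](CCCC)(CCCC)CCCC | intermediate (not isolated)
26 | tetracyclic 12,15-dione (bicyclo[3.2.1]octane closed, C16 as CH2) | C1C(=O)[C@]23C[C@H]1C(=O)C[C@H]2[C@]1(COC3=O)[C@@H](OC(C)=O)CC[C@@](C)(COC(C)=O)[C@H]1CO[Si](c4ccccc4)(c5ccccc5)C(C)(C)C | intermediate
27 | C12 1,3-dithiolane of 26 | C1C(=O)[C@]23C[C@H]1C6(SCCS6)C[C@H]2[C@]1(COC3=O)[C@@H](OC(C)=O)CC[C@@](C)(COC(C)=O)[C@H]1CO[Si](c4ccccc4)(c5ccccc5)C(C)(C)C | intermediate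
28 | 12-deoxo 15-ketone (16,17-dinor-methylene precursor) | C1C(=O)[C@]23C[C@H]1CC[C@H]2[C@]1(COC3=O)[C@@H](OC(C)=O)CC[C@@](C)(COC(C)=O)[C@H]1CO[Si](c4ccccc4)(c5ccccc5)C(C)(C)C | intermediate
29 | C16 (N-methylanilino)methyl ketone (Mannich base, C16 configuration immaterial) | CN(CC1C(=O)[C@]23C[C@H]1CC[C@H]2[C@]1(COC3=O)[C@@H](OC(C)=O)CC[C@@](C)(COC(C)=O)[C@H]1CO[Si](c4ccccc4)(c5ccccc5)C(C)(C)C)c6ccccc6 | intermediate (not isolated)
30 | O6 tert-butyldiphenylsilyl ether of the target | C=C1C(=O)[C@]23C[C@H]1CC[C@H]2[C@]1(COC3=O)[C@@H](OC(C)=O)CC[C@@](C)(COC(C)=O)[C@H]1CO[Si](c4ccccc4)(c5ccccc5)C(C)(C)C | intermediate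
31 | CNP0105570.2 | C=C1C(=O)[C@]23C[C@H]1CC[C@H]2[C@]1(COC3=O)[C@@H](OC(C)=O)CC[C@@](C)(COC(C)=O)[C@H]1CO | target

## Step count and weak points

Total step count: 20. Longest linear sequence: 19 steps (steps 2–20, from 3 to 31); step 1 is the only step outside it.

Step 7 (key step, the only one that carries the label "Proposed new method:"). The most likely failure is that no cycloadduct forms. The trisubstituted iminium ion is hindered and pyrone 2 is a weak diene, so the free amine may instead be consumed by conjugate ring opening of 2; exo orientation and the wrong regiochemistry are secondary risks. The fallback uses known reaction types only, sets out from 13 and comes back to the route at 17. It builds ring A by a normal-demand Diels–Alder reaction in which the quaternary C4 comes from the dienophile, and the carbon that is formyl in 13 becomes C1. Addition of MeMgBr to 13 gives the allylic alcohol F1, MnO2 oxidation the methyl enone F2, and tBuMe2SiOTf/Et3N the 2-silyloxydiene F3. Cycloaddition of F3 with methacrolein, catalysed by a proline-derived cationic oxazaborolidine activated with Tf2NH, gives the cyclohexene aldehyde F4; the formyl carbon ends para to the silyloxy carbon, and its endo orientation puts C19 cis to C6. NaBH4 reduces the C19 aldehyde to the alcohol F5. The silyl enol ether then reacts with 2-methoxy-1,3-dioxolane and BF3·OEt2 at C10 on the face anti to C6, which introduces C9 as its dioxolane and gives ketone F6. Axial attack of NaBH4 on the C1 carbonyl gives the equatorial alcohol, which is 17.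

Step 15. The most likely failure is incomplete facial discrimination, because C9 is flanked on both sides (O1 acetate on C1, CH2OSitBuPh2 on C5), so the C8/C9 diastereomer with ring C syn to C5 may form as well. Slow addition at the neopentyl C9 with heterodiene reactivity of 22 is the second concern. The fallback sets out from 22 and comes back at 26, replacing substrate control in a concerted addition by catalyst control in a stepwise one. Mukaiyama–Michael addition of 23 to 22 is run with Cu(OTf)2 and (S,S)-2,2'-isopropylidenebis(4-tert-butyl-2-oxazoline), which bind the 1,3-dicarbonyl unit of 22 to divalent copper and select the face at C9. Hydrolytic work-up gives the vinyl ketone F7. Treatment of F7 with Bu4N[Ph3SiF2] as a mild base closes ring C by Michael addition of C8 to C14, and the enolate formed is 25, which alkylates C16 as in step 16 to give 26.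

Step 16. The most likely failure is that the enolate 25 reacts otherwise than by alkylation: proton transfer from the acidic C16 position, or retro-Michael opening of ring C with expulsion of the stabilised C8 carbanion, leading to loss of regiochemistry or to condensation products. The fallback sets out from 24 and comes back at 28; it forms the same bond by a radical and also avoids the two-ketone differentiation of step 17. Finkelstein exchange (NaI, acetone) gives the iodomethyl ketone F8. With Bu3SnH and Et3B/air the electrophilic C16 radical adds to the electron-rich C13 of the silyl enol ether, and hydrogen transfer gives the C12 silyl ether F9. Mild acid frees the C12 alcohol F10, and PhOC(S)Cl/pyridine gives the thionocarbonate F11. Barton–McCombie reduction of F11 (Bu3SnH, AIBN, PhMe, 90 °C) gives 28.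

Step 14. The most likely failure is a slow condensation at the neopentyl C9 aldehyde, during which the chloromethyl ketone is destroyed by the amine catalyst or by self-alkylation. The fallback sets out from 19 and comes back at 22; it makes the C8=C9 bond before the ester bond. Condensation of 19 with methyl 4-chloro-3-oxobutanoate under TiCl4/pyridine in THF gives the open-chain alkylidene keto ester F12 as a mixture of geometric isomers. DDQ removes the PMB group to give alcohol F13, and catalytic camphorsulfonic acid in toluene lactonises it to 22; the geometric isomers interconvert under these conditions.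

## Further compounds

F1 | step 7 | (E)-5-(tert-butyldiphenylsilyloxy)-3-[(4-methoxybenzyloxy)methyl]pent-3-en-2-ol (carbinol centre racemic) | CC(O)/C(COCc1ccc(OC)cc1)=C/CO[Si](c1ccccc1)(c1ccccc1)C(C)(C)C
F2 | step 7 | (E)-5-(tert-butyldiphenylsilyloxy)-3-[(4-methoxybenzyloxy)methyl]pent-3-en-2-one | CC(=O)/C(COCc1ccc(OC)cc1)=C/CO[Si](c1ccccc1)(c1ccccc1)C(C)(C)C
F3 | step 7 | (E)-2-(tert-butyldimethylsilyloxy)-5-(tert-butyldiphenylsilyloxy)-3-[(4-methoxybenzyloxy)methyl]penta-1,3-diene | C=C(O[Si](C)(C)C(C)(C)C)/C(COCc1ccc(OC)cc1)=C/CO[Si](c1ccccc1)(c1ccccc1)C(C)(C)C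
F4 | step 7 | ring A cyclohexene aldehyde: C1(OSitBuMe2)=C10(CH2OPMB), C4 with CH3 and CHO (C19), C5 with CH2OSitBuPh2 cis to the formyl group | C1(COCc2ccc(OC)cc2)=C(O[Si](C)(C)C(C)(C)C)CC[C@@](C)(C=O)[C@H]1CO[Si](c3ccccc3)(c4ccccc4)C(C)(C)C
F5 | step 7 | C19 alcohol of F4 | C1(COCc2ccc(OC)cc2)=C(O[Si](C)(C)C(C)(C)C)CC[C@@](C)(CO)[C@H]1CO[Si](c3ccccc3)(c4ccccc4)C(C)(C)C
F6 | step 7 | ring A C1 ketone with C10 bearing 1,3-dioxolan-2-yl (C9) and CH2OPMB (C20), C19 alcohol | C6(OCCO6)[C@]1(COCc3ccc(OC)cc3)C(=O)CC[C@@](C)(CO)[C@H]1CO[Si](c4ccccc4)(c5ccccc5)C(C)(C)C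
F7 | step 15 | Michael adduct: saturated spiro lactone with C9 bearing the 2-oxobut-3-enyl chain (C11–C14) syn to C1 and C8 bearing H and chloroacetyl (C8 epimers) | C=CC(=O)C[C@H]2[C@]1(COC(=O)C2C(=O)CCl)[C@@H](OC(C)=O)CC[C@@](C)(COC(C)=O)[C@H]1CO[Si](c4ccccc4)(c5ccccc5)C(C)(C)C
F8 | step 16 | iodoacetyl analogue of 24 | ICC(=O)[C@]23CC=C(O[Si](C)(C)C)C[C@H]2[C@]1(COC3=O)[C@@H](OC(C)=O)CC[C@@](C)(COC(C)=O)[C@H]1CO[Si](c4ccccc4)(c5ccccc5)C(C)(C)C
F9 | step 16 | tetracyclic 15-ketone with C12 trimethylsilyloxy group (C12 configuration immaterial) | C1C(=O)[C@]23C[C@H]1C(O[Si](C)(C)C)C[C@H]2[C@]1(COC3=O)[C@@H](OC(C)=O)CC[C@@](C)(COC(C)=O)[C@H]1CO[Si](c4ccccc4)(c5ccccc5)C(C)(C)C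
F10 | step 16 | tetracyclic 15-ketone with C12 hydroxyl group (C12 configuration immaterial) | C1C(=O)[C@]23C[C@H]1C(O)C[C@H]2[C@]1(COC3=O)[C@@H](OC(C)=O)CC[C@@](C)(COC(C)=O)[C@H]1CO[Si](c4ccccc4)(c5ccccc5)C(C)(C)C
F11 | step 16 | C12 O-phenyl thionocarbonate of F10 | C1C(=O)[C@]23C[C@H]1C(OC(=S)Oc6ccccc6)C[C@H]2[C@]1(COC3=O)[C@@H](OC(C)=O)CC[C@@](C)(COC(C)=O)[C@H]1CO[Si](c4ccccc4)(c5ccccc5)C(C)(C)C
F12 | step 14 | open-chain alkylidene keto ester: C9=C8 with C8 bearing CO2CH3 (C7) and chloroacetyl, O20 PMB (geometric isomers) | COC(=O)C(C(=O)CCl)=C[C@]1(COCc3ccc(OC)cc3)[C@@H](OC(C)=O)CC[C@@](C)(COC(C)=O)[C@H]1CO[Si](c4ccccc4)(c5ccccc5)C(C)(C)C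
F13 | step 14 | C20 alcohol of F12 | COC(=O)C(C(=O)CCl)=C[C@]1(CO)[C@@H](OC(C)=O)CC[C@@](C)(COC(C)=O)[C@H]1CO[Si](c4ccccc4)(c5ccccc5)C(C)(C)C
A1 | alternative 1 | cyclobutane photoadduct with siloxane bridge | CC(C)(C)[Si](C)(C)OCCC[C@@]12C[C@H]3[C@@H]1[C@@](C)(CCC2=O)CO[Si]3(C)C
A2 | alternative 2 | 12-oxo-15-deoxo bicyclo[3.2.1]octane lactone with exo-methylene group | C=C1C[C@]23C[C@H]1C(=O)C[C@H]2[C@]1(COC3=O)[C@@H](O[Si](C)(C)C(C)(C)C)CC[C@@](C)(CO[Si](C)(C)C(C)(C)C)[C@H]1COCc1ccc(OC)cc1
A3 | alternative 3 | ring A ketone with quaternary C10 and free C20 alcohol | CC(C)(C)[Si](C)(C)OCCC[C@]1(CO)C(=O)CC[C@@](C)(COCc2ccc(OC)cc2)[C@H]1CO[Si](C(C)C)(C(C)C)C(C)C
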